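## Analysis of the target

The target is (3R)-5,7-dimethoxy-3-{6-[(2S,5R,7S)-7-methyl-1,6-dioxaspiro[4.4]nonan-2-yl]hexyl}isobenzofuran-1(3H)-one. It has three parts: a 5,7-dimethoxyphthalide (benzene ring A, C3a to C7a, fused to γ-lactone ring B through C1, O2 and C3), an unbranched chain of six methylenes (C1' on C3 to C6'), and a 1,6-dioxaspiro[4.4]nonane. Ring C of the spiroketal (O1'', C2'', C3'', C4'', C5'') carries the chain on C2''; ring D (C5'', O6'', C7'', C8'', C9'') carries a methyl group on C7''. The four stereocentres are C3 (R), C2'' (S), C5'' (R) and C7'' (S). In this isomer each ring oxygen is trans to the alkyl group of the other ring: O6'' is trans to the chain on ring C and O1'' is trans to the methyl group on ring D. C3 lies six methylenes from the spiroketal, so it cannot be controlled by the other stereocentres and needs a reagent or catalyst. The ketal at C5'' epimerises through an oxocarbenium ion under protic or strong Lewis acid, the lactone is opened by hydroxide or alkoxide, and ring A is electron-rich and easily attacked by electrophiles. The difficulty is C5'': it joins two five-membered rings, neither epimer has a decisive anomeric or steric advantage, and equilibration should therefore give both. The strategy rests on the fact that C5'' can be made from the enol ether carbon of a dihydrofuran (C4''=C5'' in ring C), where the face anti to the C2'' chain can be addressed under kinetic control.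

## Retrosynthetic reasoning

**22 to 14 and 17.** The C3–C1' bond is cut, and with it the lactone C1–O2 bond. This is the only bond that joins a stereocentre to an unfunctionalised chain, and it separates the cheap aromatic half from the valuable spiroketal half. The terminal alkene of 14 is inert through the earlier steps and becomes a carbon nucleophile only at the end. The forward reaction must add C1' to the aldehyde carbon of 17 on one face under catalyst control, and the alkoxide so formed must close ring B on the neighbouring ester without acid. The lactone is made last because it would not survive the basic and organometallic steps before it.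

**17 to 16 to 15.** The aldehyde carbon of 17 is the future C3 and is the methyl carbon of toluate 15. Only the oxidation level changes: radical bromination to 16, then oxygen transfer from an amine N-oxide. The ester of 15 is already the future C1.

**14 to 12.** A hydroxyl is put back on C4''. It is the trace of an epoxide and has no place in the target, so the forward step is a radical deoxygenation through 13, chosen because it is neutral and does not ionise the ketal.

**12 to 10 (through 11).** The C5''–O6'' bond and the C4''–O bond are cut, which leads to enol ether 10 with its free side-chain hydroxyl. The cut is made in ring D and not in ring C because the enol ether then sits in the ring that carries the long hexenyl chain, the larger of the two groups available to shield one face. The forward reaction has to epoxidise only the enol ether, do so anti to the C2'' chain, and deliver the hydroxyl to C5'' on the face the epoxide oxygen leaves.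

**10 to 9 to 4 and 7.** The C5''–C9'' bond is cut. The vinylic hydrogen on C5'' of 4 is the most acidic one in the molecule, so 4 can be metallated there and alkylated by the primary iodide 7. The hydroxyl is carried as a silyl ether and freed by fluoride, because any acid would close the spiroketal at once and without control.

**4 to 3 to 2 to 1.** Ring C is opened at O1''–C5'': an alkynol cycloisomerisation turns the terminal alkyne carbon of 3 into C5''. The C3''–C4'' bond of 3 comes from acetylide opening of epoxide 2, and C2'' is set by hydrolytic kinetic resolution of the commercial racemate 1.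

**7 to 6 to 5.** C7'' is taken from the chiral pool: the primary hydroxyl of diol 5 becomes the iodide and the secondary one the silyl ether.

## Alternatives that were turned down

**Alternative 1:** Both ortho bonds of ring A, C3a–C3 and C7a–C1, are cut.
- Forward step: the aryne released from 2-bromo-3,5-dimethoxyphenyl trifluoromethanesulfonate A1 by halogen–lithium exchange would be attacked at the future C3a by the lithium acetylide of (2S,5R,7S)-2-(hept-6-yn-1-yl)-7-methyl-1,6-dioxaspiro[4.4]nonane A2. The aryllithium formed at the future C7a would be carboxylated to the 2-alkynyl-4,6-dimethoxybenzoic acid A3. Cyclisation to the (Z)-alkylidenephthalide A4 and asymmetric hydrogenation would follow.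
- For it: two aryl C–C bonds form in one flask. The regiochemistry is sound, since the nucleophile adds to the aryne carbon remote from the flanking methoxy group and leaves the carbanion next to it. It avoids both the benzylic bromination of an electron-rich ring and the organozinc chemistry.
- Against it: A2 already contains the finished spiroketal, so C5'' is left unsolved. An acetylide is a sluggish partner for an aryne and competes with the alkyllithium and with the product aryllithium, so A2 would be needed in excess. The closure of A3 needs a π-acidic metal salt and control of 5-exo against 6-endo attack. C3 would then depend on hydrogenating a trisubstituted enol ester, and both catalysts put C5'' at risk.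
- Comparison: it is as convergent as the chosen route and stronger in assembling ring A's substituents at once. The chosen route sets C3 and closes ring B in a single non-acidic operation and controls C5''.

**Alternative 2:** Ring A itself is disconnected at C3a–C7a.
- Forward step: the β,δ-diketo dioxinone A5, which carries the C3 carbinol as a triethylsilyl ether and the complete chain and spiroketal, would be enolised by an amine. The dioxinone α-carbon would add to the ketone next to the silyloxy carbon, and loss of water would aromatise the ring to the benzodioxinone A6.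
- For it: the conditions are weakly basic and metal-free, which the spiroketal tolerates as well as it tolerates the chosen endgame. C3 arrives as a preformed carbinol, so no late catalytic asymmetric addition is needed, and on this point it is stronger. The two phenol oxygens come out differentiated.
- Against it: ring A with exactly this substitution is already present in 15. Building it costs several acylation steps on the most valuable fragment. The C3 carbon of A5 is α to a ketone and can enolise under the conditions of the key step. After A6 there remain two O-methylations, opening of the acetonide, desilylation and lactonisation. C5'' is not addressed.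
- Comparison: it is weaker in step count and in the integrity of C3. The chosen route buys the arene and spends its steps on the spiro centre.

**Alternative 3:** The two bonds flanking the latent ketone carbon, C3''–C4'' and C8''–C9'', are cut.
- Forward step: the azaenolate of acetone dimethylhydrazone A7 would open (S)-2-methyloxirane A8. A second deprotonation at the other methyl group would open epoxide 2, giving the dihydroxy hydrazone A9. Cleavage of the hydrazone and acid-induced ketalisation would give 14 together with its C5'' epimer F1.
- For it: the whole backbone with C2'' and C7'' is made in one flask from two epoxides. The spiroketal is reached in about three operations against ten in the chosen route, with no tin, no dioxirane and no transition metal. On step economy and on the reliability of each single step it is clearly stronger.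
- Against it: C5'' is formed under thermodynamic control, where 14 and F1 should be of similar energy. They are non-polar isomeric oils, hard to separate, and every later contact with acid would mix them again.
- Comparison: the chosen route pays about seven more steps for a kinetically defined C5'' and for the hydroxylated intermediate 12, at which stereoisomers differ in polarity. The thermodynamic closure is kept as the fallback to the key step.

Key step: step 8

Remarks on the chemistry:
- Locants: phthalide C1 to C7a; chain C1' (on C3) to C6' (on C2''); spiroketal O1'', C2'', C3'', C4'', C5'' (spiro), O6'', C7'', C8'', C9''. The double-primed locants are also used for the furan intermediates.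
- (salen)Co(OAc) stands for [N,N'-bis(3,5-di-tert-butylsalicylidene)cyclohexane-1,2-diaminato]cobalt acetate, a trivalent cobalt complex. Its (S,S) antipode is assumed to leave the (S)-epoxide unreacted, as expected for simple 1-alkyl oxiranes.
- The (1S,2S)-bis(triflamide) ligand is assumed to give the (R)-carbinol with the aryl aldehyde 17, following the usual sense of this catalyst with aromatic aldehydes.

## Route

Step 1
Reactants: 1 rac-2-(hex-5-en-1-yl)oxirane (1,2-epoxy-7-octene)
Product: 2 (2S)-2-(hex-5-en-1-yl)oxirane
Conditions: (S,S)-(salen)Co(OAc) (0.5 mol %), H2O (0.55 equiv), neat, 0 °C to rt; distillation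
Reagents that add atoms: none
Why: Jacobsen hydrolytic kinetic resolution: the chiral cobalt complex should hydrolyse the (R)-epoxide much faster, so the unreacted (S)-epoxide can be distilled from the diol; this fixes C2''.

Step 2
Reactants: 2 (2S)-2-(hex-5-en-1-yl)oxirane
Product: 3 (4S)-dec-9-en-1-yn-4-ol
Conditions: LiC≡CH·H2NCH2CH2NH2, DMSO, 0 °C to rt; then H2O
Reagents that add atoms: lithium acetylide (as its ethane-1,2-diamine complex), [Li]C#C
Why: SN2 opening of a terminal epoxide by an acetylide at the unsubstituted carbon; the stereocentre is not involved and becomes the homopropargylic carbinol carbon.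

Step 3
Reactants: 3 (4S)-dec-9-en-1-yn-4-ol
Product: 4 (2S)-2-(hex-5-en-1-yl)-2,3-dihydrofuran
Conditions: Mo(CO)6 (25 mol %), Et3N, Et2O, hν (350 nm); then 3, rt, dark
Reagents that add atoms: none
Why: Alkynol cycloisomerisation through a metal vinylidene: the terminal alkyne rearranges on zerovalent molybdenum, the hydroxyl adds to the vinylidene α-carbon, and the amine converts the cyclic oxacarbene into the endocyclic enol ether. Molybdenum is preferred to tungsten because the five-membered oxacarbene should be released more readily from it; the terminal alkene cannot form a vinylidene and C2'' is untouched.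

Step 4
Reactants: 5 (3S)-butane-1,3-diol
Product: 6 (2S)-4-iodobutan-2-ol
Conditions: I2, PPh3, imidazole, CH2Cl2, 0 °C
Reagents that add atoms: iodine, [I][I]
Why: Garegg–Samuelsson iodination: the alkoxyphosphonium ion forms and is displaced far faster at the unhindered primary hydroxyl, and the stereocentre carries the untouched secondary hydroxyl.

Step 5
Reactants: 6 (2S)-4-iodobutan-2-ol
Product: 7 tert-butyl{[(2S)-4-iodobutan-2-yl]oxy}dimethylsilane
Conditions: TBSCl, imidazole, DMF, rt
Reagents that add atoms: tert-butyldimethylsilyl chloride, CC(C)(C)[Si](C)(C)Cl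
Why: Imidazole-promoted silylation of a secondary alcohol; this ether withstands the organolithium step and is later removed by fluoride under basic conditions.

Step 6
Reactants: 4 (2S)-2-(hex-5-en-1-yl)-2,3-dihydrofuran; 7 tert-butyl{[(2S)-4-iodobutan-2-yl]oxy}dimethylsilane
Product: 9 (2S)-5-[(3S)-3-(tert-butyldimethylsilyloxy)butyl]-2-(hex-5-en-1-yl)-2,3-dihydrofuran, via 5-lithio-2,3-dihydrofuran 8 (not isolated)
Conditions: t-BuLi, THF, −78 to 0 °C; then 7, THF/DMPU, −78 °C to rt; chromatography on Et3N-treated silica
Reagents that add atoms: none
Why: α-Lithiation of a cyclic enol ether followed by SN2 alkylation: t-BuLi removes the vinylic hydrogen on C5'', which is acidified by the ring oxygen, and the vinyllithium displaces the primary iodide to form the C5''–C9'' bond; neither stereocentre is touched.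

Step 7
Reactants: 9 (2S)-5-[(3S)-3-(tert-butyldimethylsilyloxy)butyl]-2-(hex-5-en-1-yl)-2,3-dihydrofuran
Product: 10 (2S)-2-(hex-5-en-1-yl)-5-[(3S)-3-hydroxybutyl]-2,3-dihydrofuran
Conditions: Bu4NF, THF, rt; used at once
Reagents that add atoms: none
Why: Fluoride-induced desilylation; the medium stays basic, so the acid-labile enol ether and its pendant hydroxyl should not close prematurely.

Step 8
Reactants: 10 (2S)-2-(hex-5-en-1-yl)-5-[(3S)-3-hydroxybutyl]-2,3-dihydrofuran
Product: 12 (2S,4S,5R,7S)-2-(hex-5-en-1-yl)-7-methyl-1,6-dioxaspiro[4.4]nonan-4-ol, via anti enol ether epoxide 11 (not isolated)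
Conditions: dimethyldioxirane (1.05 equiv, acetone solution), CH2Cl2, −78 °C; then Ti(OiPr)4 (2 equiv), −78 to 0 °C; aq. NaHCO3
Reagents that add atoms: dimethyldioxirane, CC1(C)OO1
Why: The dioxirane transfers oxygen to the electron-rich C4''=C5'' enol ether through a spiro transition state, on the ring face opposite the C2'' chain, to give epoxide 11. Ti(OiPr)4 then exchanges one isopropoxide for the side-chain hydroxyl and binds the epoxide oxygen; as the C5''–O(epoxide) bond lengthens towards an oxocarbenium ion, the titanium-bound alkoxide is delivered to C5'' on the face the epoxide oxygen is leaving. The closest known reaction type is the titanium-mediated kinetic epoxide-opening spirocyclisation of six-membered glycal epoxides with retention at the anomeric carbon; 11 is its ring-contracted analogue. Ring D closes by a 5-exo-tet attack of O6'' on C5'', the breaking C–O bond lying outside the new ring. C4'' is set by the face of epoxidation, which the C2'' chain controls sterically, and C5'' is set by the syn delivery enforced by the O–Ti–O bridge, so both trace back to that face; C2'' and C7'' are spectators. Chemoselectivity for the enol ether over the terminal alkene is secured by its far higher nucleophilicity and by one equivalent of oxidant at −78 °C. Facial selectivity is likely to be moderate because the chain is two atoms from C4''; the syn epoxide would give the C4'',C5'' bis-epimer, a diastereomer that should be separable at this hydroxylated stage. Retention over inversion is secured by adding the titanium reagent at −78 °C before untemplated opening can begin and by excluding protic additives, and Ti(OiPr)4 is too weak a Lewis acid to re-ionise the product ketal at 0 °C.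

Step 9
Reactants: 12 (2S,4S,5R,7S)-2-(hex-5-en-1-yl)-7-methyl-1,6-dioxaspiro[4.4]nonan-4-ol
Product: 13 O-[(2S,4S,5R,7S)-2-(hex-5-en-1-yl)-7-methyl-1,6-dioxaspiro[4.4]nonan-4-yl] 1H-imidazole-1-carbothioate
Conditions: 1,1'-thiocarbonyldiimidazole, DMAP (cat.), toluene, 80 °C
Reagents that add atoms: 1,1'-thiocarbonyldiimidazole, S=C(n1ccnc1)n1ccnc1
Why: Thioacylation of the secondary hydroxyl, the first stage of a Barton–McCombie deoxygenation; the conditions are basic and non-ionising, so C5'' is not at risk.

Step 10
Reactants: 13 O-[(2S,4S,5R,7S)-2-(hex-5-en-1-yl)-7-methyl-1,6-dioxaspiro[4.4]nonan-4-yl] 1H-imidazole-1-carbothioate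
Product: 14 (2S,5R,7S)-2-(hex-5-en-1-yl)-7-methyl-1,6-dioxaspiro[4.4]nonane
Conditions: Bu3SnH, AIBN (cat.), toluene, 100 °C; chromatography on Et3N-treated silica
Reagents that add atoms: none
Why: Barton–McCombie deoxygenation: the stannyl radical adds to the thiocarbonyl sulfur, the C4''–O bond fragments and the secondary radical takes hydrogen from the stannane. The radical next to the ketal carbon should not expel a ketal oxygen, the medium is neutral so C5'' keeps its configuration, and the thiocarbonyl group is a far better radical acceptor than the isolated alkene.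

Step 11
Reactants: 15 methyl 2,4-dimethoxy-6-methylbenzoate
Product: 16 methyl 2-(bromomethyl)-4,6-dimethoxybenzoate
Conditions: NBS (1.05 equiv), AIBN (cat.), PhCF3, reflux, visible light
Reagents that add atoms: N-bromosuccinimide, O=C1CCC(=O)N1Br
Why: Wohl–Ziegler benzylic bromination; a radical chain in a non-polar solvent favours hydrogen abstraction from the methyl group over ionic bromination of the ring.

Step 12
Reactants: 16 methyl 2-(bromomethyl)-4,6-dimethoxybenzoate
Product: 17 methyl 2-formyl-4,6-dimethoxybenzoate
Conditions: 4-methylmorpholine N-oxide (3 equiv), 4 Å molecular sieves, MeCN, rt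
Reagents that add atoms: 4-methylmorpholine N-oxide, C[N+]1([O-])CCOCC1
Why: Amine N-oxide oxidation of a benzylic halide (a Kornblum-type oxidation): O-alkylation of the N-oxide and base-induced elimination give the aldehyde at room temperature, below the temperature at which the bromo ester would lactonise.

Step 13
Reactants: 14 (2S,5R,7S)-2-(hex-5-en-1-yl)-7-methyl-1,6-dioxaspiro[4.4]nonane; 17 methyl 2-formyl-4,6-dimethoxybenzoate
Product: 22 (3R)-5,7-dimethoxy-3-{6-[(2S,5R,7S)-7-methyl-1,6-dioxaspiro[4.4]nonan-2-yl]hexyl}isobenzofuran-1(3H)-one, via alkyldiethylborane 18 (not isolated), via dialkylzinc 19 (not isolated), via mixed alkylzinc 20 (not isolated), via zinc alkoxide of the hydroxy ester 21 (not isolated)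
Conditions: Et2BH (from BH3·SMe2 and Et3B), Et2O, 0 °C to rt; Et2Zn (neat), 0 °C, then evaporation; Zn(CH2SiMe3)2, Et2O, 0 °C; 17 (1.2 equiv), Ti(OiPr)4, (1S,2S)-1,2-bis(trifluoromethanesulfonamido)cyclohexane (8 mol %), toluene, −20 °C to rt; H2O; chromatography on Et3N-treated silica
Reagents that add atoms: none
Why: Anti-Markovnikov hydroboration puts boron on C1', and boron–zinc exchange followed by comproportionation with Zn(CH2SiMe3)2 gives a mixed zinc reagent in which only the primary alkyl group transfers, so none of 14 is wasted. The chiral titanium bis(sulfonamide) catalyst directs the catalytic enantioselective organozinc addition to one face of the aldehyde and sets C3 as R. The resulting alkoxide attacks the neighbouring ester and closes ring B with loss of methoxide, so no acid meets the spiroketal.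

## Compound list

1 | rac-2-(hex-5-en-1-yl)oxirane (1,2-epoxy-7-octene) | C=CCCCCC1CO1 | starting material
2 | (2S)-2-(hex-5-en-1-yl)oxirane | C=CCCCC[C@H]1CO1 | intermediate
3 | (4S)-dec-9-en-1-yn-4-ol | C=CCCCC[C@H](O)CC#C | intermediate
4 | (2S)-2-(hex-5-en-1-yl)-2,3-dihydrofuran | C=CCCCC[C@H]1CC=CO1 | intermediate
5 | (3S)-butane-1,3-diol | C[C@H](O)CCO | starting material
6 | (2S)-4-iodobutan-2-ol | C[C@H](O)CCI | intermediate
7 | tert-butyl{[(2S)-4-iodobutan-2-yl]oxy}dimethylsilane | C[C@H](O[Si](C)(C)C(C)(C)C)CCI | intermediate
8 | (2S)-2-(hex-5-en-1-yl)-5-lithio-2,3-dihydrofuran (not isolated) | C=CCCCC[C@H]1CC=C([Li])O1 | intermediate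
9 | (2S)-5-[(3S)-3-(tert-butyldimethylsilyloxy)butyl]-2-(hex-5-en-1-yl)-2,3-dihydrofuran | C=CCCCC[C@H]1CC=C(CC[C@H](C)O[Si](C)(C)C(C)(C)C)O1 | intermediate
10 | (2S)-2-(hex-5-en-1-yl)-5-[(3S)-3-hydroxybutyl]-2,3-dihydrofuran | C=CCCCC[C@H]1CC=C(CC[C@H](C)O)O1 | intermediate
11 | (2S)-4,5-epoxy-2-(hex-5-en-1-yl)-5-[(3S)-3-hydroxybutyl]tetrahydrofuran, oxirane oxygen trans to the C2 chain (not isolated) | C=CCCCC[C@H]1C[C@@H]2O[C@]2(CC[C@H](C)O)O1 | intermediate
12 | (2S,4S,5R,7S)-2-(hex-5-en-1-yl)-7-methyl-1,6-dioxaspiro[4.4]nonan-4-ol | C=CCCCC[C@H]1C[C@H](O)[C@@]3(CC[C@H](C)O3)O1 | intermediate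
13 | O-[(2S,4S,5R,7S)-2-(hex-5-en-1-yl)-7-methyl-1,6-dioxaspiro[4.4]nonan-4-yl] 1H-imidazole-1-carbothioate | C=CCCCC[C@H]1C[C@H](OC(=S)n2ccnc2)[C@@]3(CC[C@H](C)O3)O1 | intermediate
14 | (2S,5R,7S)-2-(hex-5-en-1-yl)-7-methyl-1,6-dioxaspiro[4.4]nonane | C=CCCCC[C@H]1CC[C@@]3(CC[C@H](C)O3)O1 | intermediate
15 | methyl 2,4-dimethoxy-6-methylbenzoate | COC(=O)c1c(C)cc(OC)cc1OC | starting material
16 | methyl 2-(bromomethyl)-4,6-dimethoxybenzoate | COC(=O)c1c(CBr)cc(OC)cc1OC | intermediate
17 | methyl 2-formyl-4,6-dimethoxybenzoate | COC(=O)c1c(C=O)cc(OC)cc1OC | intermediate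
18 | diethyl{6-[(2S,5R,7S)-7-methyl-1,6-dioxaspiro[4.4]nonan-2-yl]hexyl}borane (not isolated) | CCB(CC)CCCCCC[C@H]1CC[C@@]3(CC[C@H](C)O3)O1 | intermediate
19 | bis{6-[(2S,5R,7S)-7-methyl-1,6-dioxaspiro[4.4]nonan-2-yl]hexyl}zinc (not isolated) | C(CCCCC[C@H]1CC[C@@]2(CC[C@H](C)O2)O1)[Zn]CCCCCC[C@H]1CC[C@@]2(CC[C@H](C)O2)O1 | intermediate
20 | {6-[(2S,5R,7S)-7-methyl-1,6-dioxaspiro[4.4]nonan-2-yl]hexyl}[(trimethylsilyl)methyl]zinc (not isolated) | C[Si](C)(C)C[Zn]CCCCCC[C@H]1CC[C@@]2(CC[C@H](C)O2)O1 | intermediate
21 | methyl 2-{(1R)-1-hydroxy-7-[(2S,5R,7S)-7-methyl-1,6-dioxaspiro[4.4]nonan-2-yl]heptyl}-4,6-dimethoxybenzoate, formed as its zinc alkoxide (not isolated) | COC(=O)c1c(OC)cc(OC)cc1[C@@H](CCCCCC[C@H]1CC[C@@]2(CC[C@H](C)O2)O1)O | intermediate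
22 | (3R)-5,7-dimethoxy-3-{6-[(2S,5R,7S)-7-methyl-1,6-dioxaspiro[4.4]nonan-2-yl]hexyl}isobenzofuran-1(3H)-one | COc1cc(OC)c2c(c1)[C@@H](CCCCCC[C@H]1CC[C@@]3(CC[C@H](C)O3)O1)OC2=O | target

## Step count and least certain steps

Total: 13 steps. Longest linear sequence: 9 steps (steps 1, 2, 3, 6, 7, 8, 9, 10 and 13, from 1 to 22). The branch from 5 joins at step 6 and the branch from 15 at step 13.

**Step 8 (key step).**
- Facial selectivity in the epoxidation may be poor, because the C2'' chain is two atoms from C4'' and a five-membered ring gives little conformational bias.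
- The very reactive epoxide may be opened by the hydroxyl before titanium has bound, with inversion or through a free oxocarbenium ion, which would scramble C5''.
- Isopropoxide may be transferred from titanium to C5'' in place of the tethered oxygen.
- Acid on work-up or on silica may epimerise the product.
- Fallback: from 10, a catalytic amount of pyridinium p-toluenesulfonate in CH2Cl2 would protonate the enol ether at C4'' and let the hydroxyl close on the oxocarbenium ion. This would give 14 directly, together with its C5'' epimer (2S,5S,7S)-2-(hex-5-en-1-yl)-7-methyl-1,6-dioxaspiro[4.4]nonane F1. The two would be separated, and F1 would be re-equilibrated under the same acid and recycled. This gives up kinetic control, makes steps 8 to 10 unnecessary and comes back to the route at 14.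

**Step 13.**
- Boron–zinc exchange or formation of the mixed reagent may be incomplete, so that ethyl groups are transferred in competition.
- The ester next to the aldehyde may chelate titanium and erode the facial selectivity; the C3 epimer is a remote diastereomer and would be hard to remove.
- Lactonisation of the doubly ortho-substituted ester may be slow.
- The Lewis acids may epimerise C5''.
- Fallback: it sets out from 14, which is converted into 20 as in step 13. Reagent 20 is added under the same titanium conditions to commercial 2-bromo-3,5-dimethoxybenzaldehyde F2, which has no ester. This gives 1-(2-bromo-3,5-dimethoxyphenyl)-7-[(2S,5R,7S)-7-methyl-1,6-dioxaspiro[4.4]nonan-2-yl]heptan-1-ol F3 as a mixture of carbinol epimers. Dess–Martin oxidation buffered with NaHCO3 gives 1-(2-bromo-3,5-dimethoxyphenyl)-7-[(2S,5R,7S)-7-methyl-1,6-dioxaspiro[4.4]nonan-2-yl]heptan-1-one F4. Corey–Bakshi–Shibata reduction with the (S)-oxazaborolidine and catecholborane, the aryl group acting as the large substituent, should give (1R)-1-(2-bromo-3,5-dimethoxyphenyl)-7-[(2S,5R,7S)-7-methyl-1,6-dioxaspiro[4.4]nonan-2-yl]heptan-1-ol F5. Carbonylation (Pd(OAc)2, Xantphos, CO at 1 atm, Et3N, toluene, 80 °C) then inserts C1 and closes ring B, and the fallback comes back to the route at 22.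

**Step 6.**
- Lithiation may be incomplete, or lithium–iodine exchange and elimination on 7 may compete with substitution, which would return 4 and consume the iodide.
- The trisubstituted enol ether of 9 may be hydrolysed on silica.
- Fallback: it sets out from 7 and 2. Iodide 7 is treated with LiC≡CH·H2NCH2CH2NH2 in DMSO to give (S)-tert-butyl(hex-5-yn-2-yloxy)dimethylsilane F6. Its lithium acetylide, with BF3·OEt2 at −78 °C, opens epoxide 2 at the terminal carbon to give (7S,13S)-13-(tert-butyldimethylsilyloxy)tetradec-1-en-9-yn-7-ol F7. A 5-endo-dig cycloisomerisation of this 3-alkyn-1-ol with a π-acid catalyst (Ph3PAuNTf2, 2,6-di-tert-butylpyridine, toluene, rt) closes ring C and gives 9, where the fallback rejoins the route. It also makes steps 2 and 3 unnecessary.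

**Step 11.**
- Ionic bromination of the electron-rich ring may compete with the radical chain.
- A second bromination at the benzylic carbon may occur.
- The bromo ester may lactonise on heating with loss of bromomethane.
- Fallback: it sets out from 15. LDA in THF at −78 °C gives the benzylic anion, which is sulfenylated with PhSSPh to methyl 2,4-dimethoxy-6-[(phenylsulfanyl)methyl]benzoate F8. One equivalent of m-CPBA at −78 °C gives methyl 2,4-dimethoxy-6-[(phenylsulfinyl)methyl]benzoate F9. Pummerer rearrangement (trifluoroacetic anhydride, 2,6-lutidine, CH2Cl2, 0 °C) and hydrolysis with aqueous NaHCO3 give 17, where the fallback comes back to the route.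

## Further compounds

F1 | step 8 | (2S,5S,7S)-2-(hex-5-en-1-yl)-7-methyl-1,6-dioxaspiro[4.4]nonane | C=CCCCC[C@H]1CC[C@]3(CC[C@H](C)O3)O1
F2 | step 13 | 2-bromo-3,5-dimethoxybenzaldehyde | O=Cc1cc(OC)cc(OC)c1Br
F3 | step 13 | 1-(2-bromo-3,5-dimethoxyphenyl)-7-[(2S,5R,7S)-7-methyl-1,6-dioxaspiro[4.4]nonan-2-yl]heptan-1-ol (both carbinol epimers) | COc1cc(OC)c(Br)c(c1)C(O)CCCCCC[C@H]1CC[C@@]2(CC[C@H](C)O2)O1
F4 | step 13 | 1-(2-bromo-3,5-dimethoxyphenyl)-7-[(2S,5R,7S)-7-methyl-1,6-dioxaspiro[4.4]nonan-2-yl]heptan-1-one | COc1cc(OC)c(Br)c(c1)C(=O)CCCCCC[C@H]1CC[C@@]2(CC[C@H](C)O2)O1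
F5 | step 13 | (1R)-1-(2-bromo-3,5-dimethoxyphenyl)-7-[(2S,5R,7S)-7-methyl-1,6-dioxaspiro[4.4]nonan-2-yl]heptan-1-ol | COc1cc(OC)c(Br)c(c1)[C@@H](CCCCCC[C@H]1CC[C@@]2(CC[C@H](C)O2)O1)O
F6 | step 6 | (S)-tert-butyl(hex-5-yn-2-yloxy)dimethylsilane | C#CCC[C@H](C)O[Si](C)(C)C(C)(C)C
F7 | step 6 | (7S,13S)-13-(tert-butyldimethylsilyloxy)tetradec-1-en-9-yn-7-ol | C=CCCCC[C@H](O)CC#CCC[C@H](C)O[Si](C)(C)C(C)(C)C
F8 | step 11 | methyl 2,4-dimethoxy-6-[(phenylsulfanyl)methyl]benzoate | COC(=O)c1c(CSc2ccccc2)cc(OC)cc1OC
F9 | step 11 | methyl 2,4-dimethoxy-6-[(phenylsulfinyl)methyl]benzoate | COC(=O)c1c(CS(=O)c2ccccc2)cc(OC)cc1OC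
A1 | alternative 1 | 2-bromo-3,5-dimethoxyphenyl trifluoromethanesulfonate | COc1cc(OC)c(Br)c(OS(=O)(=O)C(F)(F)F)c1
A2 | alternative 1 | (2S,5R,7S)-2-(hept-6-yn-1-yl)-7-methyl-1,6-dioxaspiro[4.4]nonane | C#CCCCCC[C@H]1CC[C@@]3(CC[C@H](C)O3)O1
A3 | alternative 1 | 2,4-dimethoxy-6-{7-[(2S,5R,7S)-7-methyl-1,6-dioxaspiro[4.4]nonan-2-yl]hept-1-yn-1-yl}benzoic acid | COc1cc(OC)c(C(=O)O)c(c1)C#CCCCCC[C@H]1CC[C@@]3(CC[C@H](C)O3)O1
A4 | alternative 1 | (3Z)-5,7-dimethoxy-3-{6-[(2S,5R,7S)-7-methyl-1,6-dioxaspiro[4.4]nonan-2-yl]hexylidene}isobenzofuran-1(3H)-one | COc1cc(OC)c2c(c1)/C(=C/CCCCC[C@H]1CC[C@@]3(CC[C@H](C)O3)O1)OC2=O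
A5 | alternative 2 | 2,2-dimethyl-6-{(5R)-11-[(2S,5R,7S)-7-methyl-1,6-dioxaspiro[4.4]nonan-2-yl]-2,4-dioxo-5-(triethylsilyloxy)undecyl}-4H-1,3-dioxin-4-one | CC1(C)OC(=O)C=C(CC(=O)CC(=O)[C@@H](CCCCCC[C@H]2CC[C@@]3(CC[C@H](C)O3)O2)O[Si](CC)(CC)CC)O1
A6 | alternative 2 | 7-hydroxy-2,2-dimethyl-5-{(1R)-7-[(2S,5R,7S)-7-methyl-1,6-dioxaspiro[4.4]nonan-2-yl]-1-(triethylsilyloxy)heptyl}-4H-benzo[d][1,3]dioxin-4-one | CC1(C)OC(=O)c2c(O1)cc(O)cc2[C@@H](CCCCCC[C@H]4CC[C@@]3(CC[C@H](C)O3)O4)O[Si](CC)(CC)CC
A7 | alternative 3 | acetone N,N-dimethylhydrazone | CC(C)=NN(C)C
A8 | alternative 3 | (S)-2-methyloxirane | C[C@H]1CO1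
A9 | alternative 3 | (2S,8S)-5-(2,2-dimethylhydrazinylidene)tetradec-13-ene-2,8-diol | C=CCCCC[C@H](O)CCC(=NN(C)C)CC[C@H](C)O
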